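## Analysis of the target

The target is an open-chain sesquineolignan with three benzene rings and no other ring. Ring A (4-hydroxy-3-methoxyphenyl) and ring B (3',5'-dimethoxy-4'-oxyphenyl) are joined by the chain C7H2–C8H(CH3)–C8'H(CH3)–C7'H2. The oxygen on C4' of ring B carries C8'' of a 1-arylpropan-1-ol unit, C8''H(CH3)–C7''H(OH)–ring C (4-hydroxy-3-methoxyphenyl).

There are four stereocentres in two vicinal pairs, insulated from each other by ring B. C8 (S) and C8' (R) have the meso-like (erythro) relationship of a 2,3-dimethylbutane-1,4-diyl chain whose ends differ only in the aryl group. C7'' (S) and C8'' (R) form an erythro aryloxy alcohol. Because the pairs cannot influence each other, each has to be set in absolute terms.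

The sensitive sites are the two free phenols, the secondary benzylic alcohol at C7'' (para to an oxygen of ring C, so prone to ionisation and hydrogenolysis), and the aryl alkyl ether at a phenol oxygen flanked by two methoxy groups, which is hard to form late. The main difficulty is C8 and C8'. They carry only methyl, hydrogen and benzyl-type carbon substituents, with no heteroatom handle, and the two chain ends are nearly alike. Most ways of making them therefore need oxidation-level corrections at C7, C7', C9 or C9'.

The plan rests on the unit C8'H(CH3)–C7'H2–C1' of ring B. It is the formal adduct of hydrogen (to C8') and the ring-B aryl group (to C7') across a 1,1-disubstituted alkene C7'=C8'(CH3). The C7'–C1' bond and the C8' centre can therefore be made in one step from an alkene that already holds C8 and an aryl bromide that already holds C7'' and C8''.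

## Retrosynthetic reasoning

**O–benzyl and O–silyl bonds (22 ⇐ 21 ⇐ 20).** The two phenols are traced back to benzyl ethers and the C7'' hydroxyl to a tert-butyldimethylsilyl ether. The phenols must be masked through enolate, Grignard and hydride chemistry. The C7'' hydroxyl must be masked in the fragment union, where a free alcohol would consume silane and copper hydride. The silyl ether is removed first, while the phenols are still capped, so that no phenoxide can expel the C7'' oxygen. Neutral hydrogenolysis of 21 is then the last step.

**C7'–C1' bond (20 ⇒ 9 + 19).** This cut divides the molecule into halves of similar size, the ring-A alkene 9 with C8 and the ring-B/ring-C bromide 19 with C7'' and C8''. Every carbon is already at its final oxidation level: C7 and C7' are CH2, C9 and C9' are CH3. The forward reaction must add hydrogen to C8' from one face under catalyst control, place the aryl group on the terminal carbon, and leave the silyl ether, the benzyl ethers and the three existing stereocentres alone. The mirror cut at C7–C1 would use the same reaction but would send the elaborate ring-B/ring-C part through the whole alkene synthesis, so it is less convergent. No benzylic deoxygenation is ever needed, which is why the labile C7'' carbinol can be on board before the union.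

**C7'=C8' and C8'–C9' bonds (9 ⇐ 8 ⇐ 6).** The isopropenyl group is traced to methyl ketone 8 by methylenation, and 8 to the N-methoxy-N-methylamide 6 by addition of one methyl nucleophile. Both operations work on a carbonyl next to C8, so they must be non-epimerising. A chelate-stabilised adduct (7) and a non-basic methylenation answer this.

**C7–C8 bond (6 ⇐ 5 ⇐ 3 + 2; 2 ⇐ 1).** C8 is a methyl-bearing carbon α to a carbonyl, the textbook case for auxiliary-controlled enolate alkylation. The propionyl imide 3 supplies C8, C9 and the future C8'. The benzylic bromide 2, made from the purchasable alcohol 1, supplies ring A and C7. The auxiliary antipode is chosen so that the benzyl group enters on the face that gives 8S.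

**C7''–H bond and O–Si bond (19 ⇐ 18 ⇐ 17).** The erythro relationship between C7'' and C8'' is the one expected from a chelate-controlled hydride addition to the α-aryloxy ketone 17. C7'' is therefore derived from C8'' and needs no second source of chirality. Silylation of 18 gives 19.

**C7''–C1'' bond (17 ⇐ 13 + 14; 13 ⇐ 12).** The aryl ketone is cut at the carbonyl–ring C bond into the N-methoxy-N-methylamide 13 and the purchasable bromide 14, used as its Grignard reagent 15. An arylmagnesium reagent is chosen because it leaves the ring-B C–Br bond of 13 intact. That bromine is carried from the start because it is the handle for the fragment union.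

**O4'–C8'' bond (12 ⇐ 10 + 11).** The hindered aryl ether is made first, while the partners are small. The phenol 10 displaces the activated hydroxyl of the lactate 11 with inversion, so the cheap (S)-hydroxy ester gives the (R)-configured C8''.

## Alternatives that were turned down

**Alternative 1:** The C8'–C9' and C7–C8 bonds are cut together. The (S)-butenolide A1, which carries ring B at C7', would take a methyl group from a methylcuprate at C8' anti to the aryl group. In the same flask it would be benzylated at C8 by bromide 2, anti to the new methyl, to give the trans,trans-lactone A2.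

- For it: diastereocontrol on a five-membered ring is about as dependable as acyclic stereocontrol gets. On this point it is stronger than the chosen route, which relies on a catalyst to override an acyclic neighbour.
- Against it: A2 is far from the target in oxidation level. The lactone carbon has to become the C9 methyl group (reduction, activation, hydride) and the C7' oxygen has to be removed by hydrogenolysis.
- A method that removes a benzylic oxygen at C7' would also threaten the benzylic C7'' oxygen and the benzyl ethers. Ring C and its side chain therefore cannot be present and must be built afterwards, in four or more steps, on a phenol flanked by two methoxy groups.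
- The γ-hydrogen of A1 is benzylic and vinylogously acidic, so base-induced loss of the controlling centre competes with conjugate addition.
- The sequence would be linear and well over a dozen steps long.

The chosen strategy gives up the ring-based control and offers in its place a convergent union with every carbon at its final oxidation level.

**Alternative 2:** The C1–C7 bond is cut. The meso anhydride A3 would be opened at one of its two enantiotopic carbonyl groups by the ring-A arylzinc bromide A4 under a chiral rhodium catalyst, to give the keto acid A5.

- For it: the relative configuration of C8 and C8' is bought with the meso starting material and needs no diastereoselection at all. One catalytic step at the outset sets the absolute configuration. Both points are stronger than in the chosen route.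
- Against it: in A5, C7 is a ketone and C7' a carboxylic acid. Ring B must be attached through a second aryl ketone, and two benzylic carbonyl groups must be reduced to CH2.
- During this, C8 and then C8' sit α to a ketone and can epimerise, which would undo exactly what the meso compound provided.
- As in Alternative 1, the benzylic deoxygenations are incompatible with the C7'' carbinol, so the ring-C side chain has to be added late at the hindered phenol.

The chosen strategy never places C8 or C8' next to a carbonyl once both exist, and it joins the complete ring-B/ring-C fragment in one step.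

**Alternative 3:** The C8–C8' bond is cut. In the allylic ester A6, the acyl part carries ring A and the (R)-configured (E)-allylic alkoxy part carries ring B. Kinetic enolisation and silylation in the flask would be followed by Ireland–Claisen rearrangement through a chair, giving the acid A7 with both centres set by transfer of the carbinol chirality.

- For it: the closed transition state makes the 8,8' relationship highly predictable. The central bond is formed directly between two aryl-bearing halves. C7 and C7' are already CH2. On predictability of the relative configuration it is at least the equal of the chosen route.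
- Against it: neither methyl group exists after the key step. The carboxyl group must be reduced to C9H3, and the propenyl group on C8' must be cleaved oxidatively in the presence of three electron-rich arenes and then reduced to C9'H3. That is four or five steps spent on oxidation level and on removing two carbons.
- The ring-C side chain again follows afterwards on the hindered phenol, and the enantioenriched allylic alcohol part needs its own synthesis.

The chosen strategy has both methyl groups in place as methyl groups from commercial materials and reaches the protected target in one step after the two fragments are made.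

Key step: step 11

Assumptions:
- (R)-DTBM-SEGPHOS is taken to be the ligand antipode whose copper hydride delivers hydrogen to the face of C8' that gives 8'R. If a first run showed the opposite sense, the mirror-image ligand would be used and nothing else in the route would change.
- Compounds 1 and 14 are taken as purchased.

## Route

Step 1
Reactants: 1 [4-(benzyloxy)-3-methoxyphenyl]methanol
Product: 2 1-(benzyloxy)-4-(bromomethyl)-2-methoxybenzene
Conditions: PBr3 (0.4 equiv), Et2O, 0 °C; used crude
Reagents that add atoms: phosphorus tribromide, BrP(Br)Br
Why: Conversion of a benzylic alcohol into the bromide through its phosphite ester (SN2 by bromide); the aryl benzyl ether and the methoxy group are inert at 0 °C, and the electron-rich bromide is used at once without chromatography.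

Step 2
Reactants: 3 (R)-4-benzyl-3-propionyloxazolidin-2-one; 2 1-(benzyloxy)-4-(bromomethyl)-2-methoxybenzene
Product: 5 (R)-4-benzyl-3-{(S)-3-[4-(benzyloxy)-3-methoxyphenyl]-2-methylpropanoyl}oxazolidin-2-one, via sodium (Z)-enolate 4 (not isolated)
Conditions: NaN(SiMe3)2 (1.1 equiv), THF, −78 °C; then 2 (1.5 equiv), −78 → −20 °C
Reagents that add atoms: none
Why: Evans asymmetric alkylation: the chelated (Z)-enolate 4 is shielded on one face by the 4-benzyl group of the (R)-auxiliary, so the benzylic bromide enters from the other face and sets C8 as S. Benzylic bromides are among the best electrophiles for this enolate.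

Step 3
Reactants: 5 (R)-4-benzyl-3-{(S)-3-[4-(benzyloxy)-3-methoxyphenyl]-2-methylpropanoyl}oxazolidin-2-one
Product: 6 (S)-3-[4-(benzyloxy)-3-methoxyphenyl]-N-methoxy-N,2-dimethylpropanamide
Conditions: Me(MeO)NH·HCl (3 equiv), AlMe3 (3 equiv), CH2Cl2, 0 °C → rt; aq potassium sodium tartrate work-up
Reagents that add atoms: N,O-dimethylhydroxylamine hydrochloride, CNOC.Cl
Why: Weinreb aminolysis of the N-acyloxazolidinone by the aluminium amide formed from AlMe3 and the amine salt; the medium is not basic, so C8 is not touched, and the auxiliary is recovered.

Step 4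
Reactants: 6 (S)-3-[4-(benzyloxy)-3-methoxyphenyl]-N-methoxy-N,2-dimethylpropanamide
Product: 8 (S)-4-[4-(benzyloxy)-3-methoxyphenyl]-3-methylbutan-2-one, via magnesium hemiaminal chelate 7 (not isolated)
Conditions: MeMgBr (1.5 equiv), THF, 0 °C; aqueous work-up
Reagents that add atoms: methylmagnesium bromide, C[Mg]Br
Why: Weinreb ketone synthesis: the adduct is held as the five-membered magnesium chelate 7 until work-up, so exactly one methyl group is delivered and the ketone is never exposed to the basic reagent, which protects C8.

Step 5
Reactants: 8 (S)-4-[4-(benzyloxy)-3-methoxyphenyl]-3-methylbutan-2-one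
Product: 9 (S)-1-(benzyloxy)-4-(2,3-dimethylbut-3-en-1-yl)-2-methoxybenzene
Conditions: Cp2TiMe2 (3 equiv), toluene/THF, 65 °C, dark
Reagents that add atoms: dimethyltitanocene Cp2TiMe2, C[Ti](C)(C1C=CC=C1)C1C=CC=C1
Why: Petasis methylenation: on heating, Cp2TiMe2 loses methane to give the methylidene Cp2Ti=CH2, which adds to the ketone in a [2+2] fashion and cycloreverts to the 1,1-disubstituted alkene. The reagent is neither basic nor strongly Lewis acidic, which is why it is preferred to a phosphorus ylide next to the enolisable C8 centre.

Step 6
Reactants: 10 4-bromo-2,6-dimethoxyphenol; 11 ethyl (S)-lactate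
Product: 12 ethyl (R)-2-(4-bromo-2,6-dimethoxyphenoxy)propanoate
Conditions: PPh3, DIAD, THF, 0 °C → rt
Reagents that add atoms: none
Why: Mitsunobu etherification: the lactate hydroxyl is activated as the alkoxyphosphonium ion and displaced by the phenoxide of 10 in an SN2 step with inversion, so the (S)-carbinol becomes the (R)-aryl ether that is C8'' of the target. The phenol is acidic enough to protonate the betaine, and the adjacent ester speeds the displacement despite the two ortho methoxy groups.

Step 7
Reactants: 12 ethyl (R)-2-(4-bromo-2,6-dimethoxyphenoxy)propanoate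
Product: 13 (R)-2-(4-bromo-2,6-dimethoxyphenoxy)-N-methoxy-N-methylpropanamide
Conditions: Me(MeO)NH·HCl (1.5 equiv), iPrMgCl (3 equiv), THF, −20 °C; aqueous work-up
Reagents that add atoms: N,O-dimethylhydroxylamine hydrochloride, CNOC.Cl
Why: Direct ester-to-Weinreb-amide exchange by the magnesium amide made in the flask; at −20 °C the C–Br bond of this electron-rich ring does not undergo halogen–magnesium exchange, and the short contact at low temperature is expected to leave C8'' untouched.

Step 8
Reactants: 13 (R)-2-(4-bromo-2,6-dimethoxyphenoxy)-N-methoxy-N-methylpropanamide; 14 1-(benzyloxy)-4-bromo-2-methoxybenzene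
Product: 17 (R)-1-[4-(benzyloxy)-3-methoxyphenyl]-2-(4-bromo-2,6-dimethoxyphenoxy)propan-1-one, via aryl Grignard reagent 15 (not isolated), via magnesium hemiaminal chelate 16 (not isolated)
Conditions: 14, Mg, THF, 40 °C; solution decanted from Mg onto 13, THF, 0 °C; aqueous work-up; product taken on without delay
Reagents that add atoms: none
Why: Weinreb ketone synthesis with the aryl Grignard reagent 15; the chelate 16 prevents over-addition and keeps the α-aryloxy ketone masked until the neutral quench, and an arylmagnesium bromide does not exchange with the ring-B bromide. Decanting from excess Mg keeps the metal away from the C–Br bond of 13.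

Step 9
Reactants: 17 (R)-1-[4-(benzyloxy)-3-methoxyphenyl]-2-(4-bromo-2,6-dimethoxyphenoxy)propan-1-one
Product: 18 (1S,2R)-1-[4-(benzyloxy)-3-methoxyphenyl]-2-(4-bromo-2,6-dimethoxyphenoxy)propan-1-ol
Conditions: Zn(BH4)2 (ethereal stock solution), Et2O/CH2Cl2, −30 → 0 °C; aqueous work-up
Reagents that add atoms: none
Why: Chelate-controlled hydride reduction (Cram chelate model): zinc bridges the carbonyl oxygen and the C8'' ether oxygen in a five-membered ring whose two faces carry the hydrogen and the methyl group of C8''; hydride enters past the hydrogen and should give the 7''S alcohol, the erythro (1S,2R) isomer. The reagent is close to neutral, so the α-centre of the ketone should not epimerise.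

Step 10
Reactants: 18 (1S,2R)-1-[4-(benzyloxy)-3-methoxyphenyl]-2-(4-bromo-2,6-dimethoxyphenoxy)propan-1-ol
Product: 19 tert-butyl{(1S,2R)-1-[4-(benzyloxy)-3-methoxyphenyl]-2-(4-bromo-2,6-dimethoxyphenoxy)propoxy}dimethylsilane
Conditions: TBSOTf, 2,6-lutidine, CH2Cl2, −78 → 0 °C
Reagents that add atoms: tert-butyldimethylsilyl trifluoromethanesulfonate, CC(C)(C)[Si](C)(C)OS(=O)(=O)C(F)(F)F
Why: Silylation of a hindered secondary benzylic alcohol with the silyl triflate and a non-nucleophilic base; the silyl ether keeps the hydroxyl from consuming silane and copper hydride in step 11 and is orthogonal to the benzyl ethers.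

Step 11
Reactants: 9 (S)-1-(benzyloxy)-4-(2,3-dimethylbut-3-en-1-yl)-2-methoxybenzene; 19 tert-butyl{(1S,2R)-1-[4-(benzyloxy)-3-methoxyphenyl]-2-(4-bromo-2,6-dimethoxyphenoxy)propoxy}dimethylsilane
Product: 20 tert-butyl{(1S,2R)-1-[4-(benzyloxy)-3-methoxyphenyl]-2-[4-((2R,3S)-4-[4-(benzyloxy)-3-methoxyphenyl]-2,3-dimethylbutyl)-2,6-dimethoxyphenoxy]propoxy}dimethylsilane (the 4,4''-di-O-benzyl 7''-O-silyl derivative of the target)
Conditions: 9 (1.5 equiv), Cu(OAc)2 (5 mol %), (R)-DTBM-SEGPHOS (5.5 mol %), [Pd(cinnamyl)Cl]2 (2 mol %), BrettPhos (4.4 mol %), NaOSiMe3 (2 equiv), MePh2SiH (3 equiv), THF, 45 °C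
Reagents that add atoms: none
Why: Dual-catalytic anti-Markovnikov hydroarylation; the closest known reaction type is the CuH/Pd-catalysed enantioselective coupling of 1,1-disubstituted alkenes with aryl bromides. Cu(OAc)2, the bisphosphine and the silane generate a monovalent copper hydride that adds across C7'=C8' of 9 with copper on the terminal C7' and hydrogen on C8', and this insertion fixes the new stereocentre. In parallel, zerovalent palladium carrying BrettPhos inserts into the C1'–Br bond of 19, the primary alkylcopper transmetallates to the divalent arylpalladium bromide, and reductive elimination forms the C7'–C1' bond, while NaOSiMe3 and the silane turn the copper bromide back into the hydride. No ring is closed. C8' is set by the catalyst: the ligand pocket tells the small methyl group from the branched C8 substituent, and because the two groups on the existing C8 centre (CH3 and CH2Ar) differ little in size, the bias of the substrate itself should be weak and the ligand should decide. The regiochemistry (copper on CH2) follows from the 1,1-disubstitution; the metal-bearing carbon C7' is not a stereocentre, so the mode of transmetallation cannot affect C8', and neither C8 nor C8' is next to a carbonyl. Cross-coupling has to outrun reduction of the C–Br bond by the hydride, which the excess of 9, the unhindered bromide carbon (two ortho hydrogens) and the fast reductive elimination from the BrettPhos complex are meant to secure; silyl and benzyl ethers are inert to both catalysts.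

Step 12
Reactants: 20 tert-butyl{(1S,2R)-1-[4-(benzyloxy)-3-methoxyphenyl]-2-[4-((2R,3S)-4-[4-(benzyloxy)-3-methoxyphenyl]-2,3-dimethylbutyl)-2,6-dimethoxyphenoxy]propoxy}dimethylsilane
Product: 21 (1S,2R)-1-[4-(benzyloxy)-3-methoxyphenyl]-2-{4-[(2R,3S)-4-[4-(benzyloxy)-3-methoxyphenyl]-2,3-dimethylbutyl]-2,6-dimethoxyphenoxy}propan-1-ol
Conditions: Bu4NF, THF, 0 °C → rt; aqueous work-up
Reagents that add atoms: none
Why: Fluoride-induced cleavage of the Si–O bond, driven by the strong Si–F bond; the phenols are still benzylated, so no phenoxide can expel the benzylic oxygen, and no stereocentre is involved.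

Step 13
Reactants: 21 (1S,2R)-1-[4-(benzyloxy)-3-methoxyphenyl]-2-{4-[(2R,3S)-4-[4-(benzyloxy)-3-methoxyphenyl]-2,3-dimethylbutyl]-2,6-dimethoxyphenoxy}propan-1-ol
Product: 22 (+)-(7''S,8S,8'R,8''R)-4,4''-dihydroxy-3,3',3'',5'-tetramethoxy-4',8''-oxy-8,8'-sesquineolignan-7''-ol
Conditions: H2 (1 atm), Pd/C (10% w/w), EtOAc/EtOH, rt; stopped after uptake of two equivalents
Reagents that add atoms: none
Why: Catalytic hydrogenolysis of the two aryl benzyl ethers under neutral conditions; aryl benzyl ethers are cleaved much faster than a secondary benzylic alcohol in a non-acidic solvent, so the target should be reached with the C7'' hydroxyl intact.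

## Compound list

1 | [4-(benzyloxy)-3-methoxyphenyl]methanol | COc1cc(CO)ccc1OCc1ccccc1 | starting material
2 | 1-(benzyloxy)-4-(bromomethyl)-2-methoxybenzene | COc1cc(CBr)ccc1OCc1ccccc1 | intermediate
3 | (R)-4-benzyl-3-propionyloxazolidin-2-one | CCC(=O)N1[C@H](Cc2ccccc2)COC1=O | starting material
4 | sodium (Z)-enolate of 3 | C/C=C(\[O-])N1[C@H](Cc2ccccc2)COC1=O.[Na+] | intermediate
5 | (R)-4-benzyl-3-{(S)-3-[4-(benzyloxy)-3-methoxyphenyl]-2-methylpropanoyl}oxazolidin-2-one | COc1cc(C[C@H](C)C(=O)N2[C@H](Cc3ccccc3)COC2=O)ccc1OCc1ccccc1 | intermediate
6 | (S)-3-[4-(benzyloxy)-3-methoxyphenyl]-N-methoxy-N,2-dimethylpropanamide | COc1cc(C[C@H](C)C(=O)N(C)OC)ccc1OCc1ccccc1 | intermediate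
7 | bromomagnesium (3S)-4-[4-(benzyloxy)-3-methoxyphenyl]-2-[methoxy(methyl)amino]-3-methylbutan-2-olate (hemiaminal chelate; new carbon unassigned) | COc1cc(C[C@H](C)C(C)(O[Mg]Br)N(C)OC)ccc1OCc1ccccc1 | intermediate
8 | (S)-4-[4-(benzyloxy)-3-methoxyphenyl]-3-methylbutan-2-one | COc1cc(C[C@H](C)C(C)=O)ccc1OCc1ccccc1 | intermediate
9 | (S)-1-(benzyloxy)-4-(2,3-dimethylbut-3-en-1-yl)-2-methoxybenzene | COc1cc(C[C@H](C)C(C)=C)ccc1OCc1ccccc1 | intermediate
10 | 4-bromo-2,6-dimethoxyphenol | COc1cc(Br)cc(OC)c1O | starting material
11 | ethyl (S)-lactate | CCOC(=O)[C@H](C)O | starting material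
12 | ethyl (R)-2-(4-bromo-2,6-dimethoxyphenoxy)propanoate | COc1cc(Br)cc(OC)c1O[C@H](C)C(=O)OCC | intermediate
13 | (R)-2-(4-bromo-2,6-dimethoxyphenoxy)-N-methoxy-N-methylpropanamide | COc1cc(Br)cc(OC)c1O[C@H](C)C(=O)N(C)OC | intermediate
14 | 1-(benzyloxy)-4-bromo-2-methoxybenzene | COc1cc(Br)ccc1OCc1ccccc1 | starting material
15 | [4-(benzyloxy)-3-methoxyphenyl]magnesium bromide | COc1cc([Mg]Br)ccc1OCc1ccccc1 | intermediate
16 | bromomagnesium (2R)-1-[4-(benzyloxy)-3-methoxyphenyl]-2-(4-bromo-2,6-dimethoxyphenoxy)-1-[methoxy(methyl)amino]propan-1-olate (hemiaminal chelate; new carbon unassigned) | COc1cc(Br)cc(OC)c1O[C@H](C)C(O[Mg]Br)(N(C)OC)c1ccc(OCc2ccccc2)c(OC)c1 | intermediate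
17 | (R)-1-[4-(benzyloxy)-3-methoxyphenyl]-2-(4-bromo-2,6-dimethoxyphenoxy)propan-1-one | COc1cc(Br)cc(OC)c1O[C@H](C)C(=O)c1ccc(OCc2ccccc2)c(OC)c1 | intermediate
18 | (1S,2R)-1-[4-(benzyloxy)-3-methoxyphenyl]-2-(4-bromo-2,6-dimethoxyphenoxy)propan-1-ol | COc1cc(Br)cc(OC)c1O[C@H](C)[C@@H](O)c1ccc(OCc2ccccc2)c(OC)c1 | intermediate
19 | tert-butyl{(1S,2R)-1-[4-(benzyloxy)-3-methoxyphenyl]-2-(4-bromo-2,6-dimethoxyphenoxy)propoxy}dimethylsilane | COc1cc(Br)cc(OC)c1O[C@H](C)[C@@H](O[Si](C)(C)C(C)(C)C)c1ccc(OCc2ccccc2)c(OC)c1 | intermediate
20 | tert-butyl{(1S,2R)-1-[4-(benzyloxy)-3-methoxyphenyl]-2-[4-((2R,3S)-4-[4-(benzyloxy)-3-methoxyphenyl]-2,3-dimethylbutyl)-2,6-dimethoxyphenoxy]propoxy}dimethylsilane | COc1cc(C[C@H](C)[C@H](C)Cc2cc(OC)c(O[C@H](C)[C@@H](O[Si](C)(C)C(C)(C)C)c3ccc(OCc4ccccc4)c(OC)c3)c(OC)c2)ccc1OCc1ccccc1 | intermediate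
21 | (1S,2R)-1-[4-(benzyloxy)-3-methoxyphenyl]-2-{4-[(2R,3S)-4-[4-(benzyloxy)-3-methoxyphenyl]-2,3-dimethylbutyl]-2,6-dimethoxyphenoxy}propan-1-ol | COc1cc(C[C@H](C)[C@H](C)Cc2cc(OC)c(O[C@H](C)[C@@H](O)c3ccc(OCc4ccccc4)c(OC)c3)c(OC)c2)ccc1OCc1ccccc1 | intermediate
22 | (+)-(7''S,8S,8'R,8''R)-4,4''-dihydroxy-3,3',3'',5'-tetramethoxy-4',8''-oxy-8,8'-sesquineolignan-7''-ol | COc1cc(C[C@H](C)[C@H](C)Cc2cc(OC)c(O[C@H](C)[C@@H](O)c3ccc(O)c(OC)c3)c(OC)c2)ccc1O | target

## Step count and least certain steps

Total step count: 13. Longest linear sequence: 8 steps (steps 1–5 or steps 6–10, followed by steps 11–13).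

**Step 11 (key step).** The most likely failure is slow hydrocupration of the α-branched 1,1-disubstituted alkene, so that reduction of the C–Br bond of 19 by the hydride outruns cross-coupling. The second risk is incomplete face selectivity at C8' if the neighbouring C8 centre works against the ligand. The fallback separates the two catalytic cycles. It sets out from 9, which would undergo copper-catalysed asymmetric hydroboration (CuCl, NaOtBu, the same antipode of DTBM-SEGPHOS, pinacolborane, THF). This would give 2-{(2R,3S)-4-[4-(benzyloxy)-3-methoxyphenyl]-2,3-dimethylbutyl}-4,4,5,5-tetramethyl-1,3,2-dioxaborolane F1, which can be purified and checked for diastereomeric purity. A Suzuki–Miyaura coupling of this primary alkylboronate with 19 (Pd(OAc)2, RuPhos, K3PO4, toluene/H2O, 90 °C) then comes back to the route at 20.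

**Step 9.** Chelation may be incomplete, because an aryl ether oxygen is a weak donor and is crowded by two methoxy groups, and this would erode the erythro selectivity. The fallback replaces chelate control by catalyst control. It sets out from 17 and uses asymmetric transfer hydrogenation of the Noyori type (RuCl(p-cymene)[(R,R)-TsDPEN], HCO2H/Et3N, rt), in which the aryl group of the ketone, not the α-substituent, is recognised. It comes back at 18, and no new compound arises on this way (F0).

**Step 3.** The aluminium amide may attack the ring carbonyl of the oxazolidinone instead of the α-branched exocyclic carbonyl, opening the auxiliary. The fallback sets out from 5. Hydrolysis with LiOH/H2O2 (THF/H2O, 0 °C) would give (S)-3-[4-(benzyloxy)-3-methoxyphenyl]-2-methylpropanoic acid F2 and the recovered auxiliary. Carbodiimide coupling of this acid with N,O-dimethylhydroxylamine hydrochloride (EDC·HCl, iPr2NEt, CH2Cl2) comes back at 6.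

**Step 6.** Alkylation of the doubly ortho-substituted phenol may be sluggish, so that the activated lactate is lost to elimination or to the hydrazide by-product. The fallback sets out from 11 and changes from redox condensation to a classical displacement. Tf2O and 2,6-lutidine (CH2Cl2, −78 °C) would give ethyl (S)-2-{[(trifluoromethyl)sulfonyl]oxy}propanoate F3. This would be displaced with inversion by the potassium phenoxide of 10 (K2CO3, MeCN, 0 °C → rt), coming back at 12.

**Step 13.** Over-reduction is the risk: hydrogenolysis of the benzylic C7''–O bond, which is activated by the para-oxygenated ring C, alongside cleavage of the benzyl ethers. The fallback sets out from 20 and reverses the order of deprotection. Hydrogenolysis with the bulky silyl ether still in place (H2, Pd/C, EtOAc) would give 4-[(1S,2R)-1-[(tert-butyldimethylsilyl)oxy]-2-{4-[(2R,3S)-4-(4-hydroxy-3-methoxyphenyl)-2,3-dimethylbutyl]-2,6-dimethoxyphenoxy}propyl]-2-methoxyphenol F4. Desilylation with acetic acid-buffered Bu4NF (THF, 0 °C), mild enough to avoid expulsion of the benzylic oxygen by a phenoxide, comes back at 22.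

## Further compounds

F1 | step 11 | 2-{(2R,3S)-4-[4-(benzyloxy)-3-methoxyphenyl]-2,3-dimethylbutyl}-4,4,5,5-tetramethyl-1,3,2-dioxaborolane | COc1cc(C[C@H](C)[C@H](C)CB2OC(C)(C)C(C)(C)O2)ccc1OCc1ccccc1
F0 | step 9 | none | none
F2 | step 3 | (S)-3-[4-(benzyloxy)-3-methoxyphenyl]-2-methylpropanoic acid | COc1cc(C[C@H](C)C(=O)O)ccc1OCc1ccccc1
F3 | step 6 | ethyl (S)-2-{[(trifluoromethyl)sulfonyl]oxy}propanoate | CCOC(=O)[C@H](C)OS(=O)(=O)C(F)(F)F
F4 | step 13 | 4-[(1S,2R)-1-[(tert-butyldimethylsilyl)oxy]-2-{4-[(2R,3S)-4-(4-hydroxy-3-methoxyphenyl)-2,3-dimethylbutyl]-2,6-dimethoxyphenoxy}propyl]-2-methoxyphenol | COc1cc(C[C@H](C)[C@H](C)Cc2cc(OC)c(O[C@H](C)[C@@H](O[Si](C)(C)C(C)(C)C)c3ccc(O)c(OC)c3)c(OC)c2)ccc1O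
A1 | alternative 1 | (S)-5-[3,5-dimethoxy-4-(methoxymethoxy)phenyl]furan-2(5H)-one | O=C1C=C[C@@H](c2cc(OC)c(OCOC)c(OC)c2)O1
A2 | alternative 1 | (3S,4S,5S)-3-[4-(benzyloxy)-3-methoxybenzyl]-5-[3,5-dimethoxy-4-(methoxymethoxy)phenyl]-4-methyldihydrofuran-2(3H)-one | COc1cc(C[C@H](C2=O)[C@H](C)[C@@H](c3cc(OC)c(OCOC)c(OC)c3)O2)ccc1OCc1ccccc1
A3 | alternative 2 | meso-(3R,4S)-3,4-dimethyldihydrofuran-2,5-dione (cis-2,3-dimethylsuccinic anhydride) | C[C@H]1[C@@H](C)C(=O)OC1=O
A4 | alternative 2 | [4-(benzyloxy)-3-methoxyphenyl]zinc bromide | COc1cc([Zn]Br)ccc1OCc1ccccc1
A5 | alternative 2 | (2S,3R)-4-[4-(benzyloxy)-3-methoxyphenyl]-2,3-dimethyl-4-oxobutanoic acid | COc1cc(C(=O)[C@H](C)[C@H](C)C(=O)O)ccc1OCc1ccccc1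
A6 | alternative 3 | (R,E)-5-[3,5-dimethoxy-4-(methoxymethoxy)phenyl]pent-3-en-2-yl 3-[4-(benzyloxy)-3-methoxyphenyl]propanoate | COc1cc(CCC(=O)O[C@H](C)/C=C/Cc2cc(OC)c(OCOC)c(OC)c2)ccc1OCc1ccccc1
A7 | alternative 3 | (2S,3S,E)-2-[4-(benzyloxy)-3-methoxybenzyl]-3-[3,5-dimethoxy-4-(methoxymethoxy)benzyl]hex-4-enoic acid | COc1cc(C[C@H](C(=O)O)[C@H](/C=C/C)Cc2cc(OC)c(OCOC)c(OC)c2)ccc1OCc1ccccc1
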